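**One step, or not.** A one-step world has starting material falling fastest at the first minute. The north-west run does otherwise: starting material still reads 95.7% at 6.00 min, then 32.5% at 12.0 min. This is an induction period, then autocatalysis: target breeds target, and target also decays.

| flask | starting material | reagent | remark | time |
|---|---|---|---|---|
| north-west | 0.23 M | 1.2 equiv | run made earlier |  |
| east | 0.12 M | 1.2 equiv | run made earlier |  |
| theta | 0.23 M | 1.20 equiv | a closed flask charged with all of it at once and left for 20 min | 20 min |
| epsilon | 0.23 M | 1.20 equiv | a single well-mixed tank run continuously and read at steady state, 20 min in it on average |  |
| delta | 0.23 M | 1.20 equiv | a tube with plug flow, the mixed feed as stated, residence time 20 min | 20 min |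
| eta | 0.23 M (fed, over 10.0 min) | 1.20 equiv | a stirred flask in which starting material is dosed at a steady rate over 10.0 min without added volume, worked up at 20 min | 20 min |

- north-west (time / min: target / %, starting material / %): 1.50: 0.2, 100.0; 3.00: 0, 99.6; 5.00: 1.6, 98.3; 6.00: 3.4, 95.7; 8.00: 17.2, 80.2; 10.0: 38.5, 52.3; 12.0: 47.7, 32.5
- east (time / min: target / %, starting material / %): 0.200: 0.4, 100.1; 0.667: 0, 100.0; 1.00: 0.3, 100.2; 1.50: 0.1, 100.1; 2.50: 0, 99.7; 3.00: 0, 100.5; 4.00: 0.3, 99.9

(readings scatter by 0.3 percentage points)

- the stated concentrations are those of everything mixed, before any reaction; amounts are the same in each set-up
- what may be going on: target -> over-reaction product; starting material + reagent + target -> 2 target; starting material + reagent -> target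
- the feed brings no volume worth counting
- the earlier runs were made in a closed, stirred flask

1. the set-up with the highest amount of target at the outlet or at the end, in percent of the starting material put in ("none" if the first two lie within 2 percentage points) (theta / epsilon / delta / eta / none)
2. amount of target at the outlet or at the end, in percent of the starting material put in, theta
3. amount of target at the outlet or at the end, in percent of the starting material put in, epsilon
4. amount of target at the outlet or at the end, in percent of the starting material put in, delta
5. amount of target at the outlet or at the end, in percent of the starting material put in, eta

**Two rates.** Let s be the fraction of starting material left and b the reagent in the same units. In the north-west run, between 8.00 min and 10.0 min, the fall of s gives a gain constant of 0.877 min⁻¹. The missing balance between 10.0 min and 12.0 min gives a loss constant of 0.123 min⁻¹. Divide gain per target at full charge by loss per target, and time drops out: this burn ratio is 8.55.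

**Two extremes.** If the feed costs nothing, eta is the closed flask at 20 min. If it costs its whole 10.0 min, eta is that flask at 10.0 min, reading 38.5%. Eta lies between, because over the feed it has received on average half of its starting material, and gain then still exceeds loss. Target's growth exponent over the feed is 4.03. Matching it to growth at full charge puts the lag at 5.66 min, so eta ends at a closed-flask clock of 14.3 min. Walking on from the last reading with both constants, I expect 47.0%. Theta and the tube delta share one clock, later than eta's. Gain per target at the last reading of the north-west run is already down to 0.150 min⁻¹ against a loss of 0.123 min⁻¹, and s falls on, so I expect both to end below eta. In the tank epsilon, gain balances loss plus washout, giving s of 35.5% and target of 18.6%.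

**The forecast.** It gave 30% for theta, 19% for epsilon, 30% for delta and 38.5% for eta, lower than my 47.0% for eta, and chose eta: “Eta wins because it spends less time in decay”.

**The result.** The flasks give 30.1%, 19.2%, 30.1% and 45.2% in that order, and eta is best.

    target → over-reaction product (k = 0.120 min⁻¹)
    starting material + reagent + target → 2 target (k = 17.0 M⁻² min⁻¹)
    starting material + reagent → target (k = 4.50 × 10⁻⁴ M⁻¹ min⁻¹)

**A richer neighbour.** Take eta with 0.39 M of starting material and the same equivalents of reagent. At fixed equivalents, gain per target scales with the square of concentration, so the burn ratio goes to 24.6, above eta's, and the exponent over the feed goes from 4.03 to 13.9. That flask ends with 0.90% of its starting material left, target at 27.2% and over-reaction product at 71.9%.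

The data are simulated for substances that don't exist; scatter was added.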